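**Retrosynthetic overview**
- Target ⇐ catalyst-controlled Rh 1,4-addition of 4-hydroxyphenylboronic acid to a 7-hydroxy-5-methoxy-8-lavandulylchromone; this sets C2, and ring B is bought.
- Chromone (rings A and C) ⇐ one-flask anionic ring transformation of a 3-(aminoacryloyl)-4-methoxy-6-alkyl-2-pyranone: the pyranone O→C acyl shift builds ring A, then the new ortho OH closes ring C on the enaminone.
- Pyranone ⇐ dehydroacetic acid (it already holds all eight core carbons) + DMF-DMA, lateral alkylation with (S)-lavandulyl iodide, O-methylation; the 5-OMe/7-OH/8-alkyl pattern is fixed by connectivity.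
- (S)-Lavandulyl iodide ⇐ Evans deconjugative prenylation of an N-senecioyl oxazolidinone, reduction, iodination.
- Ring order: A, then C (both in step 8); ring B arrives intact in step 9.

Assumption: the sense of induction in step 9 is taken from the Hayashi model ((S)-biaryl bisphosphine → 2S); if the first run gives the 2R series, the (R)-ligand is used instead.

**Step 1**
Reactants: 1 (4S)-4-benzyl-1,3-oxazolidin-2-one; 2 3-methylbut-2-enoyl chloride
Product: 4 (4S)-4-benzyl-3-(3-methylbut-2-enoyl)-1,3-oxazolidin-2-one, via lithium oxazolidinide 3 (not isolated)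
Conditions: n-BuLi, THF, −78 °C; then 2, −78 → 0 °C
Reagents that add atoms: none
Why: N-acylation of the lithiated Evans oxazolidinone with an acid chloride is the standard imide synthesis and forms no stereocentre.

**Step 2**
Reactants: 4; 5 1-bromo-3-methylbut-2-ene (prenyl bromide)
Product: 7 (4S)-4-benzyl-3-[(2S)-5-methyl-2-(prop-1-en-2-yl)hex-4-enoyl]-1,3-oxazolidin-2-one, via sodium dienolate 6 (not isolated)
Conditions: NaHMDS (1.05 equiv), THF, −78 °C; then 5, −78 → −40 °C
Reagents that add atoms: none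
Why: Evans deconjugative α-alkylation: γ-deprotonation gives the chelated (Z)-dienolate 6, which is prenylated at the α-carbon on the face opposite the benzyl group, setting the (2S) centre that becomes the lavandulyl carbon.

**Step 3**
Reactants: 7
Product: 8 (2S)-5-methyl-2-(prop-1-en-2-yl)hex-4-en-1-ol ((S)-lavandulol)
Conditions: LiBH4, MeOH (1 equiv), Et2O, 0 °C
Reagents that add atoms: none
Why: Reductive cleavage of the N-acyl oxazolidinone by LiBH4 gives the primary alcohol without touching the alkenes or the α-stereocentre and returns the auxiliary.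

**Step 4**
Reactants: 8
Product: 9 (3S)-3-(iodomethyl)-2,6-dimethylhepta-1,5-diene ((S)-lavandulyl iodide)
Conditions: I2, PPh3, imidazole, CH2Cl2, 0 °C → rt
Reagents that add atoms: iodine, II
Why: Appel-type (Garegg–Samuelsson) iodination is an SN2 reaction at the CH2 group, so the neighbouring stereocentre is untouched.

**Step 5**
Reactants: 10 dehydroacetic acid (3-acetyl-4-hydroxy-6-methyl-2H-pyran-2-one); 11 N,N-dimethylformamide dimethyl acetal
Product: 12 3-[(2E)-3-(dimethylamino)prop-2-enoyl]-4-hydroxy-6-methyl-2H-pyran-2-one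
Conditions: PhMe, 80 °C
Reagents that add atoms: none
Why: Enaminone formation by condensation of DMF-DMA with the acetyl CH3 of dehydroacetic acid (the known reactive site) installs the future C2–C3 unit and leaves the 6-CH3 as the only acidic sp3 C–H.

**Step 6**
Reactants: 12; 9
Product: 14 3-[(2E)-3-(dimethylamino)prop-2-enoyl]-4-hydroxy-6-[(3S)-6-methyl-3-(prop-1-en-2-yl)hept-5-en-1-yl]-2H-pyran-2-one, via dilithium dianion 13 (not isolated)
Conditions: LDA (2.05 equiv), THF–DMPU, −78 °C; then 9, −78 → −20 °C; AcOH quench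
Reagents that add atoms: none
Why: Lateral (vinylogous) alkylation of a 4-hydroxy-6-methyl-2-pyranone dianion: the last-formed 6-CH2 carbanion displaces the primary iodide by SN2, and the stereocentre of 9 is not involved.

**Step 7**
Reactants: 14
Product: 15 3-[(2E)-3-(dimethylamino)prop-2-enoyl]-4-methoxy-6-[(3S)-6-methyl-3-(prop-1-en-2-yl)hept-5-en-1-yl]-2H-pyran-2-one
Conditions: Me2SO4, K2CO3, acetone, reflux
Reagents that add atoms: dimethyl sulfate, COS(=O)(=O)OC
Why: O-methylation of the 4-hydroxy-2-pyranone (as in the standard preparation of 4-methoxy-6-methyl-2-pyranone) fixes the oxygen that becomes 5-OMe before the oxygens that become 7-OH and O1 are set free.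

**Step 8**
Reactants: 15
Product: 19 7-hydroxy-5-methoxy-8-[(2R)-5-methyl-2-(prop-1-en-2-yl)hex-4-en-1-yl]-4H-chromen-4-one, via pyranone carbanion 16 (not isolated), via ketene enolate 17 (not isolated), via aryl enaminone 18 (not isolated)
Conditions: LiHMDS (3 equiv), THF, −78 → 55 °C; then AcOH, EtOH, 55 °C (same flask)
Reagents that add atoms: none
Why: Proposed new method: LiHMDS removes the vinylogously acidic C–H next to C6 (the same anion type as in step 6), the lactone-enolate form of 16 expels the ring oxygen from the carbonyl carbon (E1cB acyl–oxygen cleavage) to give the (Z)-dienyl ketene enolate 17, and after bond rotation the enolate carbon attacks the ketene carbon (anion-accelerated 6π closure, as in the last stage of a Danheiser benzannulation), so that tautomerisation gives the resorcinolate of 18 (ring A; a net O→C acyl shift, the carbon analogue of a Dimroth rearrangement, driven by aromatisation); AcOH then closes ring C by addition of the only ortho OH to the enaminone with loss of Me2NH (standard chromone synthesis); the closest known reactions are the base-mediated ring fission–Claisen recyclisation of 2-pyranones to acylphloroglucinols (tetraacetic acid lactone → phloroacetophenone) and isocoumarin → naphthol rearrangements; no stereocentre is formed and the side-chain centre is not acidic.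

**Step 9**
Reactants: 19; 20 4-hydroxyphenylboronic acid
Product: 21 (2S)-7-hydroxy-2-(4-hydroxyphenyl)-5-methoxy-8-[(2R)-5-methyl-2-(prop-1-en-2-yl)hex-4-en-1-yl]-2,3-dihydro-4H-chromen-4-one (kushenol U)
Conditions: [Rh(OH)(cod)]2 (3 mol %), (S)-MeO-F12-BIPHEP (6.6 mol %), CH2Cl2–H2O, 25 °C
Reagents that add atoms: none
Why: Rh-catalysed asymmetric 1,4-addition of an arylboronic acid to a chromone (Hayashi–Miyaura reaction with the electron-poor bisphosphine developed for chromone → flavanone additions) delivers the aryl group to one face of C2 under catalyst control (2S), independent of the remote side-chain centre, and the neutral conditions avoid retro-oxa-Michael racemisation.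

**Compound list**
1 | (4S)-4-benzyl-1,3-oxazolidin-2-one | O=C1N[C@@H](Cc2ccccc2)CO1 | starting material
2 | 3-methylbut-2-enoyl chloride | CC(C)=CC(Cl)=O | starting material
3 | lithium (4S)-4-benzyl-2-oxo-1,3-oxazolidin-3-ide | [Li+].O=C1[N-][C@@H](Cc2ccccc2)CO1 | intermediate (not isolated)
4 | (4S)-4-benzyl-3-(3-methylbut-2-enoyl)-1,3-oxazolidin-2-one | CC(C)=CC(=O)N1C(=O)OC[C@@H]1Cc1ccccc1 | intermediate
5 | 1-bromo-3-methylbut-2-ene | CC(C)=CCBr | starting material
6 | sodium (1Z)-1-[(4S)-4-benzyl-2-oxo-1,3-oxazolidin-3-yl]-3-methylbuta-1,3-dien-1-olate | [Na+].[O-]/C(=C\C(C)=C)N1C(=O)OC[C@@H]1Cc1ccccc1 | intermediate (not isolated)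
7 | (4S)-4-benzyl-3-[(2S)-5-methyl-2-(prop-1-en-2-yl)hex-4-enoyl]-1,3-oxazolidin-2-one | C=C(C)[C@H](CC=C(C)C)C(=O)N1C(=O)OC[C@@H]1Cc1ccccc1 | intermediate
8 | (2S)-5-methyl-2-(prop-1-en-2-yl)hex-4-en-1-ol | C=C(C)[C@H](CC=C(C)C)CO | intermediate
9 | (3S)-3-(iodomethyl)-2,6-dimethylhepta-1,5-diene | C=C(C)[C@H](CC=C(C)C)CI | intermediate
10 | 3-acetyl-4-hydroxy-6-methyl-2H-pyran-2-one (dehydroacetic acid) | CC(=O)C1=C(O)C=C(C)OC1=O | starting material
11 | N,N-dimethylformamide dimethyl acetal | COC(OC)N(C)C | starting material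
12 | 3-[(2E)-3-(dimethylamino)prop-2-enoyl]-4-hydroxy-6-methyl-2H-pyran-2-one | CN(C)/C=C/C(=O)C1=C(O)C=C(C)OC1=O | intermediate
13 | dilithium dianion of 12 (4-olate, 6-CH2 carbanion) | [Li+].[Li+].[CH2-]C1=CC([O-])=C(C(=O)/C=C/N(C)C)C(=O)O1 | intermediate (not isolated)
14 | 3-[(2E)-3-(dimethylamino)prop-2-enoyl]-4-hydroxy-6-[(3S)-6-methyl-3-(prop-1-en-2-yl)hept-5-en-1-yl]-2H-pyran-2-one | C=C(C)[C@H](CC=C(C)C)CCC1=CC(O)=C(C(=O)/C=C/N(C)C)C(=O)O1 | intermediate
15 | 3-[(2E)-3-(dimethylamino)prop-2-enoyl]-4-methoxy-6-[(3S)-6-methyl-3-(prop-1-en-2-yl)hept-5-en-1-yl]-2H-pyran-2-one | C=C(C)[C@H](CC=C(C)C)CCC1=CC(OC)=C(C(=O)/C=C/N(C)C)C(=O)O1 | intermediate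
16 | lithium salt of 15 deprotonated at the CH2 on C6 (side-chain centre unchanged) | [Li+].C=C(C)[C@H](CC=C(C)C)C[CH-]C1=CC(OC)=C(C(=O)/C=C/N(C)C)C(=O)O1 | intermediate (not isolated)
17 | lithium enolate of the ring-opened acylketene, O=C=C(acyl)–C(OMe)=CH–C(O⁻)=CH–CH2–CH(isopropenyl)–prenyl (side-chain centre unchanged) | [Li+].C=C(C)[C@H](CC=C(C)C)CC=C([O-])C=C(OC)C(=C=O)C(=O)/C=C/N(C)C | intermediate (not isolated)
18 | (2E)-1-{2,4-dihydroxy-6-methoxy-3-[(2R)-5-methyl-2-(prop-1-en-2-yl)hex-4-en-1-yl]phenyl}-3-(dimethylamino)prop-2-en-1-one | C=C(C)[C@H](CC=C(C)C)Cc1c(O)cc(OC)c(C(=O)/C=C/N(C)C)c1O | intermediate (not isolated)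
19 | 7-hydroxy-5-methoxy-8-[(2R)-5-methyl-2-(prop-1-en-2-yl)hex-4-en-1-yl]-4H-chromen-4-one | C=C(C)[C@H](CC=C(C)C)Cc1c(O)cc(OC)c2c1OC=CC2=O | intermediate
20 | 4-hydroxyphenylboronic acid | OB(O)c1ccc(O)cc1 | starting material
21 | (2S)-7-hydroxy-2-(4-hydroxyphenyl)-5-methoxy-8-[(2R)-5-methyl-2-(prop-1-en-2-yl)hex-4-en-1-yl]-2,3-dihydro-4H-chromen-4-one (kushenol U) | C=C(C)[C@H](CC=C(C)C)Cc1c(O)cc(OC)c2c1O[C@H](c1ccc(O)cc1)CC2=O | target

**Totals**
Total step count: 9. Longest linear sequence: 8 steps (1 → 2 → 3 → 4 → 6 → 7 → 8 → 9).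

**Three steps most likely to fail**

Step 8 (ring transformation). The anion 16 may not ring-open, or the ketene 17 may be intercepted before C-closure. The fallback sets out from 15 and separates ring fission from ring closure. NaOMe in MeOH at 0 °C opens the enol lactone (Crombie-type ring fission; the vinylogous-amide acyl group resists retro-Claisen loss) to the open-chain methyl ester methyl (8S)-2-[(2E)-3-(dimethylamino)prop-2-enoyl]-3-methoxy-11-methyl-5-oxo-8-(prop-1-en-2-yl)dodeca-2,10-dienoate F1. In a separate flask, LDA (2.2 equiv, THF, −78 → 0 °C) converts this ester into its dianion, whose terminal ketone enolate carbon attacks the ester (Harris-type Claisen cyclisation, methanol lost). This comes back to the route at 18, which is closed to 19 with AcOH as in step 8.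

Step 6 (lateral alkylation). The stabilised dianion 13 may react too slowly with the β-branched iodide, or cause E2 elimination. The fallback sets out from 9 and installs the side chain before the acyl group. Iodide 9 alkylates the more nucleophilic dianion of commercial 4-hydroxy-6-methyl-2H-pyran-2-one (LDA 2 equiv, THF–DMPU; the literature lateral alkylation) to give 4-hydroxy-6-[(3S)-6-methyl-3-(prop-1-en-2-yl)hept-5-en-1-yl]-2H-pyran-2-one F2. C3-acetylation with AcOH/DCC/DMAP (O-acylation, then DMAP-mediated O→C shift, as in pogostone syntheses) gives 3-acetyl-4-hydroxy-6-[(3S)-6-methyl-3-(prop-1-en-2-yl)hept-5-en-1-yl]-2H-pyran-2-one F3. Condensation with 11 (PhMe, 80 °C) then comes back to the route at 14.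

Step 9 (asymmetric arylation). The acidic 7-OH on an electron-rich chromone and the free phenol of 20 may slow the addition or erode selectivity. The fallback sets out from 19 and masks both phenols. TBSCl/imidazole (DMF) gives 7-[(tert-butyldimethylsilyl)oxy]-5-methoxy-8-[(2R)-5-methyl-2-(prop-1-en-2-yl)hex-4-en-1-yl]-4H-chromen-4-one F4. The Rh/(S)-MeO-F12-BIPHEP addition is then run with commercial 4-(tert-butyldimethylsilyloxy)phenylboronic acid to give (2S)-7-[(tert-butyldimethylsilyl)oxy]-2-{4-[(tert-butyldimethylsilyl)oxy]phenyl}-5-methoxy-8-[(2R)-5-methyl-2-(prop-1-en-2-yl)hex-4-en-1-yl]-2,3-dihydro-4H-chromen-4-one F5. HF·pyridine (THF, 0 °C; non-basic, so C2 is not epimerised) removes both silyl groups and comes back to the route at 21.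

**Further compounds**
F1 | step 8 | methyl (8S)-2-[(2E)-3-(dimethylamino)prop-2-enoyl]-3-methoxy-11-methyl-5-oxo-8-(prop-1-en-2-yl)dodeca-2,10-dienoate | C=C(C)[C@H](CC=C(C)C)CCC(=O)CC(OC)=C(C(=O)OC)C(=O)/C=C/N(C)C
F2 | step 6 | 4-hydroxy-6-[(3S)-6-methyl-3-(prop-1-en-2-yl)hept-5-en-1-yl]-2H-pyran-2-one | C=C(C)[C@H](CC=C(C)C)CCC1=CC(O)=CC(=O)O1
F3 | step 6 | 3-acetyl-4-hydroxy-6-[(3S)-6-methyl-3-(prop-1-en-2-yl)hept-5-en-1-yl]-2H-pyran-2-one | C=C(C)[C@H](CC=C(C)C)CCC1=CC(O)=C(C(C)=O)C(=O)O1
F4 | step 9 | 7-[(tert-butyldimethylsilyl)oxy]-5-methoxy-8-[(2R)-5-methyl-2-(prop-1-en-2-yl)hex-4-en-1-yl]-4H-chromen-4-one | C=C(C)[C@H](CC=C(C)C)Cc1c(O[Si](C)(C)C(C)(C)C)cc(OC)c2c1OC=CC2=O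
F5 | step 9 | (2S)-7-[(tert-butyldimethylsilyl)oxy]-2-{4-[(tert-butyldimethylsilyl)oxy]phenyl}-5-methoxy-8-[(2R)-5-methyl-2-(prop-1-en-2-yl)hex-4-en-1-yl]-2,3-dihydro-4H-chromen-4-one | C=C(C)[C@H](CC=C(C)C)Cc1c(O[Si](C)(C)C(C)(C)C)cc(OC)c2c1O[C@H](c1ccc(O[Si](C)(C)C(C)(C)C)cc1)CC2=O
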